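Start from the late readings; they choose what to charge next.

| setting | dusk | spring | midnight | amber | green | red | ochre |
|---|---|---|---|---|---|---|---|
| substrate | 0.21 M | 0.10 M | 0.16 M | 0.21 M (fed, over 20.0 h) | 0.21 M | 0.21 M | 0.21 M |
| free catalyst | 0.42 mM | 0.42 mM | 0.42 mM | 0.42 mM | 0.42 mM | 0.42 mM | 0.42 mM |
| remark | run made earlier | run made earlier | run made earlier | all but substrate at the start; substrate goes in evenly over 20.0 h, the run ends at 25 h | everything together in a closed stirred flask, run for 25 h | one stirred flow tank at steady state, fed with the mixture as stated, mean residence time 25 h | a single well-mixed tank run continuously and read at steady state, 250 h in it on average |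
| time |  |  |  | 25 h | 25 h |  |  |

| run | time / h | intermediate / % | target / % |
|---|---|---|---|
| dusk | 4.00 | 10.3 | 1.4 |
| dusk | 8.00 | 16.3 | 3.5 |
| dusk | 12.0 | 20.6 | 6.0 |
| dusk | 15.0 | 22.3 | 10.3 |
| spring | 8.00 | 16.6 | 4.1 |
| spring | 15.0 | 23.5 | 10.1 |
| spring | 25.0 | 27.1 | 21.6 |
| spring | 30.0 | 28.8 | 28.0 |
| midnight | 2.50 | 7.2 | 0.7 |
| midnight | 6.00 | 13.3 | 2.7 |
| midnight | 12.0 | 21.0 | 7.3 |
| midnight | 30.0 | 27.6 | 25.8 |

(readings scatter by 0.5 percentage points)

- the stated concentrations are those of everything mixed, before any reaction; amounts are the same in each set-up
- the feed brings no volume worth counting
- the earlier runs were made in a closed, stirred flask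

* the set-up with the highest amount of intermediate at the outlet or at the end, in percent of the substrate put in ("none" if the first two lie within 2 percentage points) (amber / green / red / ochre / none)
* amount of intermediate at the outlet or at the end, in percent of the substrate put in, amber
* amount of intermediate at the outlet or at the end, in percent of the substrate put in, green
* amount of intermediate at the outlet or at the end, in percent of the substrate put in, red
* amount of intermediate at the outlet or at the end, in percent of the substrate put in, ochre

In the midnight run, take target gained per hour for each unit of intermediate standing. Freeze the free catalyst over a window, and the second step is pseudo-first-order, so this ratio is one constant. Up to 12.0 h it reads 0.0494 /h. From there to 30.0 h it reads 0.0423 /h, less than the first. Read that as free catalyst being lost, and assume the loss follows the molar target standing. Between the window midpoints the target fraction sums to 1.37 h. Scaled to a charge of 0.21 M, that gives 0.148 /h. Call this the kill constant: the fraction of free catalyst lost per hour with the whole charge standing as target. At a scatter of 0.5 percentage points it stays a rough reading. Substrate left by difference in the spring run reads a first step of 0.0280 /h.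

Now decide. In a steady tank, free catalyst arrives with the feed and leaves by wash-out and by loss. Its fraction of the feed is therefore one over one plus kill constant times target fraction times residence time. For ochre, I reckon that 87.5% of the charge has reacted. With the catalyst frozen, I reckon ochre at 6.55% intermediate. With the kill constant, target comes to 38.9%. In this reckoning loss beats wash-out, free catalyst stands at 6.48%, and intermediate reaches 48.6%. The same reckoning puts red near 23.6%. The spring reading at 25.0 h puts green near 27.1%, though spring held less substrate, and I place amber below green. My figure for ochre stands higher than both, so charge ochre.

The forecast gave 22.5%, 27.5%, 19.5% and 8.5% for amber, green, red and ochre, and chose green: “Batch wins clearly.”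

The flask gives 21.6%, 27.1%, 21.7% and 39.1% in that order, and the best is ochre.

    substrate → intermediate (k = 0.0280 /h)
    free catalyst + intermediate → free catalyst + target (k = 120 /M/h)
    free catalyst + target → spent catalyst (k = 0.790 /M/h)
    substrate + intermediate → side product (k = 0.0340 /M/h)

In green, with each step taken net, intermediate is made 2.06 times faster than it is used at 10.3 h, and 1.28 times faster at 25.0 h. It is still gaining at the end of green. Ochre came 9.5 points under my reckoning. The kill constant, with green's target fraction summed to 2.24 h, leaves 71.8% free catalyst at 25.0 h. Green holds 70.4%.

Read green on to 2.5 d. The summed target grows to 12.6 h, and the kill constant leaves 15.5% free catalyst. The computed flask holds 11.0%, with intermediate at 35.4%.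

The runs are calculated for an exercise.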